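**Retrosynthetic overview**
- Last step: regioselective O-demethylation at C5 and C6 of a pentamethoxy flavone whose 4'-OH is already free.
- Key disconnection C2–C1': the chromone C2 (normally the electrophilic β-carbon of the enone) is used as a nucleophile, a 2-zincated chromone, and joined to the ipso carbon of a 4-iodophenol.
- Ring B is bought preformed as a dimethoxyphenol and only iodinated para to OH.
- Ring A is bought preformed as a hydroxy-trimethoxy-acetophenone.
- Ring order: pyranone ring C is closed on ring A first (enaminone cyclization); ring B is attached last.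

Assumption: the target has no stereocentre and no configurationally stable axis, so it is a single achiral compound and no stereocontrol is needed.

**Step 1**
Reactants: 1 1-(6-hydroxy-2,3,4-trimethoxyphenyl)ethan-1-one
Product: 3 5,6,7-trimethoxy-4H-chromen-4-one, via enaminone 2 (not isolated)
Conditions: DMF-DMA (2 equiv), toluene, 110 °C, 3 h; evaporate; conc. HCl, CH2Cl2, 40 °C, 1 h
Reagents that add atoms: N,N-dimethylformamide dimethyl acetal (DMF-DMA), COC(OC)N(C)C
Why: Condensation of the methyl ketone with the amide acetal gives the enaminone, and acid-promoted intramolecular oxa-Michael addition of the ortho phenol with loss of dimethylamine closes ring C (enaminone chromone synthesis); no stereocentre is formed.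

**Step 2**
Reactants: 4 2,5-dimethoxyphenol
Product: 5 4-iodo-2,5-dimethoxyphenol
Conditions: NIS (1.0 equiv), MeCN, -20 → 0 °C, dark, 2 h
Reagents that add atoms: N-iodosuccinimide (NIS), O=C1CCC(=O)N1I
Why: Electrophilic aromatic iodination goes to C4, which is para to the hydroxyl, ortho to the 5-methoxy group and the least hindered of the activated positions.

**Step 3**
Reactants: 3 5,6,7-trimethoxy-4H-chromen-4-one; 5 4-iodo-2,5-dimethoxyphenol
Product: 7 2-(4-hydroxy-2,5-dimethoxyphenyl)-5,6,7-trimethoxy-4H-chromen-4-one, via chromon-2-ylzinc chloride 6 (not isolated)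
Conditions: 3 (1.6 equiv), TMPZnCl·LiCl (1.7 equiv), THF, 25 °C, 1 h; then added over 1 h to 5 (1.0 equiv), Pd(OAc)2 (2 mol %), SPhos (4 mol %), THF, 25 → 50 °C; aq. NH4Cl
Reagents that add atoms: none
Why: C2–H zincation with the hindered zinc amide makes the normally electrophilic enone β-carbon a β-acylvinyl (α-alkoxyvinyl) zinc nucleophile, a homoenolate-type reversed-polarity reagent, and Negishi cross-coupling joins it to the electrophilic ipso carbon of the aryl iodide, the free phenol being tolerated because arylzinc halides transmetalate faster than ArOH protonates them and 6 is in excess.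

**Step 4**
Reactants: 7 2-(4-hydroxy-2,5-dimethoxyphenyl)-5,6,7-trimethoxy-4H-chromen-4-one
Product: 8 5,6-dihydroxy-2-(4-hydroxy-2,5-dimethoxyphenyl)-7-methoxy-4H-chromen-4-one
Conditions: 48 % aq. HBr, AcOH (1:2), 100 °C, argon, ca. 2 h, HPLC control, stop at the 5,6-diol
Reagents that add atoms: none
Why: Regioselective acidolytic ether cleavage (bromide attack on the protonated methyl ether) removes first the 5-methoxy group, activated by the protonated peri carbonyl, and then the 6-methoxy group, twisted out of conjugation by its two ortho neighbours, before the coplanar 7-, 2'- and 5'-methoxy groups react; no stereocentre is involved.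

**Compound list**
1 | 1-(6-hydroxy-2,3,4-trimethoxyphenyl)ethan-1-one | CC(=O)c1c(O)cc(OC)c(OC)c1OC | starting material
2 | (E)-3-(dimethylamino)-1-(6-hydroxy-2,3,4-trimethoxyphenyl)prop-2-en-1-one (enaminone) | CN(C)/C=C/C(=O)c1c(O)cc(OC)c(OC)c1OC | intermediate
3 | 5,6,7-trimethoxy-4H-chromen-4-one | COc1cc2occc(=O)c2c(OC)c1OC | intermediate
4 | 2,5-dimethoxyphenol | COc1ccc(OC)c(O)c1 | starting material
5 | 4-iodo-2,5-dimethoxyphenol | COc1cc(I)c(OC)cc1O | intermediate
6 | (5,6,7-trimethoxy-4-oxo-4H-chromen-2-yl)zinc chloride, LiCl-complexed in THF | COc1cc2oc([Zn]Cl)cc(=O)c2c(OC)c1OC | intermediate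
7 | 2-(4-hydroxy-2,5-dimethoxyphenyl)-5,6,7-trimethoxy-4H-chromen-4-one | COc1cc(-c2cc(=O)c3c(OC)c(OC)c(OC)cc3o2)c(OC)cc1O | intermediate
8 | 5,6-dihydroxy-2-(4-hydroxy-2,5-dimethoxyphenyl)-7-methoxy-4H-chromen-4-one | COc1cc(-c2cc(=O)c3c(O)c(O)c(OC)cc3o2)c(OC)cc1O | target

**Totals**
Total step count: 4. Longest linear sequence: 3 steps (1 → 3 → 7 → 8); step 2 is a one-step side branch.

**Steps most likely to fail, with fallbacks**

Step 3 (key coupling). The risks are protonolysis of zinc reagent 6 by the free phenol and slow oxidative addition of the electron-rich iodide. The fallback sets out from 3, through the same zinc reagent 6, and comes back to the route at 7. Reagent 6 is quenched with Bu3SnCl (THF, 25 °C) and the product is isolated as 5,6,7-trimethoxy-2-(tributylstannyl)-4H-chromen-4-one F1, a proton-stable form of the same C2 nucleophile. F1 is then coupled with 5 under Stille conditions (Pd(PPh3)4 5 mol %, copper iodide CuI 10 mol %, DMF, 80 °C), which are indifferent to the phenolic OH, to give 7.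

Step 4 (selective demethylation). The risks are loss of a ring B methyl ether or of the 7-methoxy group. The fallback sets out from 3 and comes back to the route at 8; it moves the demethylation ahead of the coupling, where no ring B ether is present and purification is simple.
- Chromone 3 with 48 % aq. HBr/AcOH (100 °C) gives 5,6-dihydroxy-7-methoxy-4H-chromen-4-one F2.
- BnBr, K2CO3, DMF, 70 °C converts it into 5,6-bis(benzyloxy)-7-methoxy-4H-chromen-4-one F3.
- TMPZnCl·LiCl (THF, 25 °C) gives [5,6-bis(benzyloxy)-7-methoxy-4-oxo-4H-chromen-2-yl]zinc chloride F4, which is coupled with 5 exactly as in step 3.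
- The coupling product is 5,6-bis(benzyloxy)-2-(4-hydroxy-2,5-dimethoxyphenyl)-7-methoxy-4H-chromen-4-one F5.
- Hydrogenolysis (H2 1 atm, palladium on carbon Pd/C, EtOAc–MeOH, 25 °C) removes both benzyl groups and gives 8.

Step 2 (iodination). The risks are an ortho/para mixture, di-iodination or oxidation of the very electron-rich phenol. The fallback does not use 4. It sets out from chromone 3 (zinc reagent 6 unchanged) with a ring B partner whose halogen position is fixed by its starting material, and it comes back to the route at 7.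
- Commercial 4-bromo-2,5-dimethoxybenzaldehyde F6 is oxidized with mCPBA (CH2Cl2, 25 °C, Dakin-type Baeyer–Villiger aryl migration) to 4-bromo-2,5-dimethoxyphenyl formate F7.
- K2CO3/MeOH (25 °C) cleaves the formate to 4-bromo-2,5-dimethoxyphenol F8.
- F8 replaces 5 in step 3 (same Pd(OAc)2/SPhos catalyst, 60 °C) and gives 7.

**Further compounds**
F1 | step 3 | 5,6,7-trimethoxy-2-(tributylstannyl)-4H-chromen-4-one | CCCC[Sn](CCCC)(CCCC)c1cc(=O)c2c(OC)c(OC)c(OC)cc2o1
F2 | step 4 | 5,6-dihydroxy-7-methoxy-4H-chromen-4-one | COc1cc2occc(=O)c2c(O)c1O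
F3 | step 4 | 5,6-bis(benzyloxy)-7-methoxy-4H-chromen-4-one | COc1cc2occc(=O)c2c(OCc2ccccc2)c1OCc1ccccc1
F4 | step 4 | [5,6-bis(benzyloxy)-7-methoxy-4-oxo-4H-chromen-2-yl]zinc chloride | COc1cc2oc([Zn]Cl)cc(=O)c2c(OCc2ccccc2)c1OCc1ccccc1
F5 | step 4 | 5,6-bis(benzyloxy)-2-(4-hydroxy-2,5-dimethoxyphenyl)-7-methoxy-4H-chromen-4-one | COc1cc(-c2cc(=O)c3c(OCc4ccccc4)c(OCc4ccccc4)c(OC)cc3o2)c(OC)cc1O
F6 | step 2 | 4-bromo-2,5-dimethoxybenzaldehyde | COc1cc(C=O)c(OC)cc1Br
F7 | step 2 | 4-bromo-2,5-dimethoxyphenyl formate | COc1cc(OC=O)c(OC)cc1Br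
F8 | step 2 | 4-bromo-2,5-dimethoxyphenol | COc1cc(Br)c(OC)cc1O
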